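## Retrosynthetic overview

1. Target 22 comes from bis-TBS ether 21 by desilylation; 21 comes from aldehyde 18 and pyranone 3 (ring A) by a lateral lithium-dienolate aldol (C2–C3) with in-situ acetylation.
2. 18 comes from enal 12 by a reagent-controlled syn thiopropionate boron aldol (C4–C5), silylation and thioester reduction.
3. 12 comes from pyranone 7 and 3-ethoxymethacrolein by a catalytic asymmetric lateral vinylogous Mukaiyama addition with allylic transposition (C7–C8, E-alkene).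
4. 7 comes from 3 and propanal by the key metal-free catalytic asymmetric lateral vinylogous Mukaiyama aldol (first two stereocentres).
5. Rings: the γ-pyranone is formed once (3, from 3-pentanone and propanoic acid) and used twice, as ring B first (steps 2–5) and as ring A last (step 9); no ring is made later.

Assumption: "IDPi" is a confined BINOL-derived imidodiphosphorimidate Brønsted acid; for it and for the Corey diazaborolidine the enantiomer named is the one taken to give the product drawn (both enantiomers are equally available), and LDA is a bought solution.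

Shorthand: TBS = tert-butyldimethylsilyl; PyA = 6-ethyl-3,5-dimethyl-4-oxo-4H-pyran-2-yl; PyB = 6-{(2S,3S)-3-[(tert-butyldimethylsilyl)oxy]pentan-2-yl}-3,5-dimethyl-4-oxo-4H-pyran-2-yl; chain numbers C2–C8 follow the name of 22.

## Route

Step 1
Reactants: 1 3-pentanone; 2 propanoic acid (two molecules are built in)
Product: 3 2,6-diethyl-3,5-dimethyl-4H-pyran-4-one
Conditions: PPA, 100 °C
Reagents that add atoms: none
Why: Double C-acylation of the ketone by propanoic acid in PPA gives the 1,3,5-triketone, which cyclodehydrates in the same medium (PPA pyranone condensation); no stereocentre.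

Step 2
Reactants: 3 2,6-diethyl-3,5-dimethyl-4H-pyran-4-one
Product: 5 tert-butyl{[(6Z)-2-ethyl-6-ethylidene-3,5-dimethyl-6H-pyran-4-yl]oxy}dimethylsilane, via 4-[(tert-butyldimethylsilyl)oxy]-2,6-diethyl-3,5-dimethylpyrylium trifluoromethanesulfonate 4 (not isolated)
Conditions: TBSOTf, CH2Cl2, 0 °C; Et3N, 0 °C → rt; pentane, filtration under Ar, Kugelrohr distillation
Reagents that add atoms: tert-butyldimethylsilyl trifluoromethanesulfonate, CC(C)(C)[Si](C)(C)OS(=O)(=O)C(F)(F)F
Why: Soft enolisation: O-silylation of the pyranone carbonyl gives the 4-silyloxypyrylium salt, whose lateral CH2 is acidic enough for Et3N to remove (pyrylium anhydrobase formation); the substrate is symmetric, and A(1,3) strain with the C5 methyl fixes the Z-ethylidene geometry.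

Step 3
Reactants: 5 tert-butyl{[(6Z)-2-ethyl-6-ethylidene-3,5-dimethyl-6H-pyran-4-yl]oxy}dimethylsilane; 6 propanal
Product: 7 2-{(2S,3S)-3-[(tert-butyldimethylsilyl)oxy]pentan-2-yl}-6-ethyl-3,5-dimethyl-4H-pyran-4-one
Conditions: (S,S)-IDPi (2 mol%), toluene, −78 → −60 °C; Et3N quench
Reagents that add atoms: none
Why: Proposed new method: catalytic asymmetric lateral (vinylogous) Mukaiyama aldol of a γ-pyranone silyl trienol ether under silylium/chiral-anion (IDPi) catalysis. The IDPi acid is silylated by 5; its confined anion pairs with O-silylated propanal and shields one aldehyde face; 5 attacks through the exocyclic carbon (restoring the aromatic 4-silyloxypyrylium) via an open antiperiplanar transition state with the aldehyde ethyl group over the ring-oxygen flank, away from the C5 methyl (anti, 2S,3S); the 4-silyloxypyrylium ion pair passes TBS+ to the next aldehyde, so the TBS group ends on the new carbinol. Closest known reactions: IDPi/disulfonimide-catalysed (vinylogous) Mukaiyama aldols of silyl ketene acetals and dienolates with aliphatic aldehydes, and the racemic lateral lithiation–aldol of 2-alkyl-4-pyranones.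

Step 4
Reactants: 7 2-{(2S,3S)-3-[(tert-butyldimethylsilyl)oxy]pentan-2-yl}-6-ethyl-3,5-dimethyl-4H-pyran-4-one
Product: 9 {[(6Z)-2-{(2S,3S)-3-[(tert-butyldimethylsilyl)oxy]pentan-2-yl}-6-ethylidene-3,5-dimethyl-6H-pyran-4-yl]oxy}trimethylsilane, via lithium (6Z)-2-{(2S,3S)-3-[(tert-butyldimethylsilyl)oxy]pentan-2-yl}-6-ethylidene-3,5-dimethyl-6H-pyran-4-olate 8 (not isolated)
Conditions: LDA, THF, −78 °C; TMSCl, −78 → −20 °C; pentane, filtration under Ar
Reagents that add atoms: chlorotrimethylsilane, C[Si](C)(C)Cl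
Why: LDA removes the unhindered CH2 proton of the remaining ethyl group faster than the tertiary, A(1,3)-shielded C–H next to the silyloxy carbon, and O-silylation gives the mixed silyl dienol ether (kinetic lateral enolisation) without touching the stereocentres.

Step 5
Reactants: 9 {[(6Z)-2-{(2S,3S)-3-[(tert-butyldimethylsilyl)oxy]pentan-2-yl}-6-ethylidene-3,5-dimethyl-6H-pyran-4-yl]oxy}trimethylsilane; 10 (E)-3-ethoxy-2-methylprop-2-enal
Product: 12 (2E,4R)-2-methyl-4-(PyB)pent-2-enal, via 2-{(2R,3S,4E)-5-ethoxy-4-methyl-3-[(trimethylsilyl)oxy]pent-4-en-2-yl}-6-{(2S,3S)-3-[(tert-butyldimethylsilyl)oxy]pentan-2-yl}-3,5-dimethyl-4H-pyran-4-one 11 (not isolated)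
Conditions: (R,R)-IDPi (3 mol%), toluene, −78 °C; then 1 M HCl, THF, 0 °C
Reagents that add atoms: water, O
Why: Proposed new method: the same IDPi silylium catalysis used as a lateral vinylogous Mukaiyama addition to a β-alkoxy enal, followed by allylic transposition. The enantiomeric catalyst fixes the face of TMS-activated 10 and, through the same anti open transition state, the face of the Z-ethylidene carbon, so the pyranone-bearing carbon is R; dilute acid then cleaves the TMS ether and the γ-hydroxy enol ether collapses by 1,3-transposition to the thermodynamic E-enal, erasing the carbinol centre. Closest known reactions: organolithium 1,2-addition to 3-alkoxyacroleins with acidic transposition (Stork–Danheiser/Wollenberg type), and IDPi-catalysed Mukaiyama aldols.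

Step 6
Reactants: 12 (2E,4R)-2-methyl-4-(PyB)pent-2-enal; 13 S-phenyl propanethioate
Product: 16 S-phenyl (2S,3S,4E,6R)-3-hydroxy-2,4-dimethyl-6-(PyB)hept-4-enethioate, via (4R,5R)-4,5-diphenyl-2-{[(1E)-1-(phenylsulfanyl)prop-1-en-1-yl]oxy}-1,3-ditosyl-1,3,2-diazaborolidine 14 (not isolated), via S-phenyl (2S,3S,4E,6R)-3-{[(4R,5R)-4,5-diphenyl-1,3-ditosyl-1,3,2-diazaborolidin-2-yl]oxy}-2,4-dimethyl-6-(PyB)hept-4-enethioate 15 (not isolated)
Conditions: 13, (R,R)-2-bromo-4,5-diphenyl-1,3-ditosyl-1,3,2-diazaborolidine (pre-formed), i-Pr2NEt, CH2Cl2, −78 → 0 °C; then 12, −78 °C; pH 7 buffer, MeOH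
Reagents that add atoms: none
Why: The chiral diazaborolidine gives the Z(O)-boron enolate of the thioester, which adds through a closed Zimmerman–Traxler transition state in which the C2-symmetric sulfonamide ligand selects the aldehyde face, giving the 2,3-syn (2S,3S) aldol under reagent control (Corey boron aldol), with no free Lewis acid or strong base to epimerise C6.

Step 7
Reactants: 16 S-phenyl (2S,3S,4E,6R)-3-hydroxy-2,4-dimethyl-6-(PyB)hept-4-enethioate
Product: 17 S-phenyl (2S,3S,4E,6R)-3-[(tert-butyldimethylsilyl)oxy]-2,4-dimethyl-6-(PyB)hept-4-enethioate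
Conditions: TBSOTf, 2,6-lutidine, CH2Cl2, −78 °C
Reagents that add atoms: tert-butyldimethylsilyl trifluoromethanesulfonate, CC(C)(C)[Si](C)(C)OS(=O)(=O)C(F)(F)F
Why: Silyl triflate silylation of the hindered allylic alcohol at −78 °C, where the hindered base enolises neither the thioester nor the lateral pyranone positions (silyl ether formation), marks this oxygen so that only the C3 oxygen is acetylated later.

Step 8
Reactants: 17 S-phenyl (2S,3S,4E,6R)-3-[(tert-butyldimethylsilyl)oxy]-2,4-dimethyl-6-(PyB)hept-4-enethioate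
Product: 18 (2S,3S,4E,6R)-3-[(tert-butyldimethylsilyl)oxy]-2,4-dimethyl-6-(PyB)hept-4-enal
Conditions: Et3SiH, 10% Pd/C, acetone, rt
Reagents that add atoms: none
Why: Fukuyama reduction: Pd inserts into the acyl–S bond and the silane delivers hydride, stopping at the aldehyde under neutral conditions that leave the pyranone, trisubstituted alkene, silyl ethers and the α-stereocentre untouched.

Step 9
Reactants: 18 (2S,3S,4E,6R)-3-[(tert-butyldimethylsilyl)oxy]-2,4-dimethyl-6-(PyB)hept-4-enal; 3 2,6-diethyl-3,5-dimethyl-4H-pyran-4-one (2 equiv)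
Product: 21 (2R,3R,4R,5S,6E,8R)-5-[(tert-butyldimethylsilyl)oxy]-4,6-dimethyl-2-(PyA)-8-(PyB)non-6-en-3-yl acetate, via lithium (6Z)-2-ethyl-6-ethylidene-3,5-dimethyl-6H-pyran-4-olate 19 (not isolated), via lithium (2R,3R,4R,5S,6E,8R)-5-[(tert-butyldimethylsilyl)oxy]-4,6-dimethyl-2-(PyA)-8-(PyB)non-6-en-3-olate 20 (not isolated)
Conditions: 3, LDA (slightly less than 3), THF, −78 °C; 18, −78 °C; Ac2O (excess), DMAP, −78 → −20 °C
Reagents that add atoms: acetic anhydride, CC(=O)OC(C)=O
Why: Lateral (vinylogous) lithium aldol addition to the α-methyl aldehyde, where Felkin–Anh attack sets C3 syn to the C4 methyl and the open transition state with the aldehyde chain over the ring-oxygen flank of the Z-dienolate sets C2/C3 anti; trapping the lithium aldolate with Ac2O acylates only this oxygen.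

Step 10
Reactants: 21 (2R,3R,4R,5S,6E,8R)-5-[(tert-butyldimethylsilyl)oxy]-4,6-dimethyl-2-(PyA)-8-(PyB)non-6-en-3-yl acetate
Product: 22 (2R,3R,4S,5S,6E,8R)-2-(6-ethyl-3,5-dimethyl-4-oxo-4H-pyran-2-yl)-5-hydroxy-8-{6-[(2S,3S)-3-hydroxypentan-2-yl]-3,5-dimethyl-4-oxo-4H-pyran-2-yl}-4,6-dimethylnon-6-en-3-yl acetate (CNP0290537.1)
Conditions: HF·pyridine, pyridine, THF, 0 °C → rt
Reagents that add atoms: none
Why: Buffered HF cleaves both secondary TBS ethers (silyl ether deprotection) under mildly acidic conditions that neither hydrolyse nor migrate the acetate and touch no stereocentre.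

## Compound list

1 | 3-pentanone | CCC(=O)CC | starting material
2 | propanoic acid | CCC(=O)O | starting material
3 | 2,6-diethyl-3,5-dimethyl-4H-pyran-4-one | CCc1oc(CC)c(C)c(=O)c1C | intermediate
4 | 4-[(tert-butyldimethylsilyl)oxy]-2,6-diethyl-3,5-dimethylpyrylium trifluoromethanesulfonate | CCc1[o+]c(CC)c(C)c(O[Si](C)(C)C(C)(C)C)c1C.[O-]S(=O)(=O)C(F)(F)F | intermediate
5 | tert-butyl{[(6Z)-2-ethyl-6-ethylidene-3,5-dimethyl-6H-pyran-4-yl]oxy}dimethylsilane | CCC1=C(C)C(O[Si](C)(C)C(C)(C)C)=C(C)/C(=C/C)O1 | intermediate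
6 | propanal | CCC=O | starting material
7 | 2-{(2S,3S)-3-[(tert-butyldimethylsilyl)oxy]pentan-2-yl}-6-ethyl-3,5-dimethyl-4H-pyran-4-one | CCc1oc([C@@H](C)[C@@H](O[Si](C)(C)C(C)(C)C)CC)c(C)c(=O)c1C | intermediate
8 | lithium (6Z)-2-{(2S,3S)-3-[(tert-butyldimethylsilyl)oxy]pentan-2-yl}-6-ethylidene-3,5-dimethyl-6H-pyran-4-olate | [Li+].[O-]C1=C(C)/C(=C/C)OC([C@@H](C)[C@@H](O[Si](C)(C)C(C)(C)C)CC)=C1C | intermediate
9 | {[(6Z)-2-{(2S,3S)-3-[(tert-butyldimethylsilyl)oxy]pentan-2-yl}-6-ethylidene-3,5-dimethyl-6H-pyran-4-yl]oxy}trimethylsilane | C/C=C1\OC([C@@H](C)[C@@H](O[Si](C)(C)C(C)(C)C)CC)=C(C)C(O[Si](C)(C)C)=C1C | intermediate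
10 | (E)-3-ethoxy-2-methylprop-2-enal (3-ethoxymethacrolein) | CCO/C=C(\C)C=O | starting material
11 | 2-{(2R,3S,4E)-5-ethoxy-4-methyl-3-[(trimethylsilyl)oxy]pent-4-en-2-yl}-6-{(2S,3S)-3-[(tert-butyldimethylsilyl)oxy]pentan-2-yl}-3,5-dimethyl-4H-pyran-4-one | CCO/C=C(\C)[C@@H](O[Si](C)(C)C)[C@@H](C)c1oc([C@@H](C)[C@@H](O[Si](C)(C)C(C)(C)C)CC)c(C)c(=O)c1C | intermediate
12 | (2E,4R)-2-methyl-4-(PyB)pent-2-enal | O=C/C(C)=C/[C@@H](C)c1oc([C@@H](C)[C@@H](O[Si](C)(C)C(C)(C)C)CC)c(C)c(=O)c1C | intermediate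
13 | S-phenyl propanethioate | CCC(=O)Sc1ccccc1 | starting material
14 | (4R,5R)-4,5-diphenyl-2-{[(1E)-1-(phenylsulfanyl)prop-1-en-1-yl]oxy}-1,3-ditosyl-1,3,2-diazaborolidine (Z(O)-boron enolate) | C/C=C(/Sc1ccccc1)OB1N(S(=O)(=O)c2ccc(C)cc2)[C@H](c2ccccc2)[C@@H](c2ccccc2)N1S(=O)(=O)c1ccc(C)cc1 | intermediate
15 | S-phenyl (2S,3S,4E,6R)-3-{[(4R,5R)-4,5-diphenyl-1,3-ditosyl-1,3,2-diazaborolidin-2-yl]oxy}-2,4-dimethyl-6-(PyB)hept-4-enethioate | O=C(Sc1ccccc1)[C@@H](C)[C@H](OB1N(S(=O)(=O)c2ccc(C)cc2)[C@H](c2ccccc2)[C@@H](c2ccccc2)N1S(=O)(=O)c1ccc(C)cc1)/C(C)=C/[C@@H](C)c1oc([C@@H](C)[C@@H](O[Si](C)(C)C(C)(C)C)CC)c(C)c(=O)c1C | intermediate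
16 | S-phenyl (2S,3S,4E,6R)-3-hydroxy-2,4-dimethyl-6-(PyB)hept-4-enethioate | O=C(Sc1ccccc1)[C@@H](C)[C@H](O)/C(C)=C/[C@@H](C)c1oc([C@@H](C)[C@@H](O[Si](C)(C)C(C)(C)C)CC)c(C)c(=O)c1C | intermediate
17 | S-phenyl (2S,3S,4E,6R)-3-[(tert-butyldimethylsilyl)oxy]-2,4-dimethyl-6-(PyB)hept-4-enethioate | O=C(Sc1ccccc1)[C@@H](C)[C@H](O[Si](C)(C)C(C)(C)C)/C(C)=C/[C@@H](C)c1oc([C@@H](C)[C@@H](O[Si](C)(C)C(C)(C)C)CC)c(C)c(=O)c1C | intermediate
18 | (2S,3S,4E,6R)-3-[(tert-butyldimethylsilyl)oxy]-2,4-dimethyl-6-(PyB)hept-4-enal | O=C[C@@H](C)[C@H](O[Si](C)(C)C(C)(C)C)/C(C)=C/[C@@H](C)c1oc([C@@H](C)[C@@H](O[Si](C)(C)C(C)(C)C)CC)c(C)c(=O)c1C | intermediate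
19 | lithium (6Z)-2-ethyl-6-ethylidene-3,5-dimethyl-6H-pyran-4-olate | [Li+].[O-]C1=C(C)/C(=C/C)OC(CC)=C1C | intermediate
20 | lithium (2R,3R,4R,5S,6E,8R)-5-[(tert-butyldimethylsilyl)oxy]-4,6-dimethyl-2-(PyA)-8-(PyB)non-6-en-3-olate (C4 reads R only because OSi outranks the C3 oxygen; geometry as in 22) | CCc1oc([C@H](C)[C@H]([O-])[C@@H](C)[C@H](O[Si](C)(C)C(C)(C)C)/C(C)=C/[C@@H](C)c2oc([C@@H](C)[C@@H](O[Si](C)(C)C(C)(C)C)CC)c(C)c(=O)c2C)c(C)c(=O)c1C.[Li+] | intermediate
21 | (2R,3R,4R,5S,6E,8R)-5-[(tert-butyldimethylsilyl)oxy]-4,6-dimethyl-2-(PyA)-8-(PyB)non-6-en-3-yl acetate (C4 reads R only because OSi outranks OAc; geometry as in 22) | CCc1oc([C@H](C)[C@H](OC(C)=O)[C@@H](C)[C@H](O[Si](C)(C)C(C)(C)C)/C(C)=C/[C@@H](C)c2oc([C@@H](C)[C@@H](O[Si](C)(C)C(C)(C)C)CC)c(C)c(=O)c2C)c(C)c(=O)c1C | intermediate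
22 | (2R,3R,4S,5S,6E,8R)-2-(6-ethyl-3,5-dimethyl-4-oxo-4H-pyran-2-yl)-5-hydroxy-8-{6-[(2S,3S)-3-hydroxypentan-2-yl]-3,5-dimethyl-4-oxo-4H-pyran-2-yl}-4,6-dimethylnon-6-en-3-yl acetate | CCc1oc([C@H](C)[C@H](OC(C)=O)[C@@H](C)[C@H](O)/C(C)=C/[C@@H](C)c2oc([C@@H](C)[C@@H](O)CC)c(C)c(=O)c2C)c(C)c(=O)c1C | target

## Step count and risks

Total steps: 10. Longest linear sequence: 10 (1/2 → 3 → 5 → 7 → 9 → 12 → 16 → 17 → 18 → 21 → 22; 3 re-enters in step 9).

The three steps most likely to fail: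

**Step 3 (proposed new method).** The pyranone product is a strong silyl acceptor, so the 4-silyloxypyrylium·IDPi ion pair is the likely resting state and turnover may be slow. The anti selectivity of the open transition state is unproven. The fallback uses known chemistry, sets out from 3 and comes back at 7. Lithium dienolate 19 (from 3, LDA, THF, −78 °C; the species also used in step 9) is added to propanal 6 in the known racemic lateral aldol to give lithium 2-(6-ethyl-3,5-dimethyl-4-oxo-4H-pyran-2-yl)pentan-3-olate F1 as a syn/anti mixture. NH4Cl quench and chromatography give racemic anti-2-ethyl-6-(3-hydroxypentan-2-yl)-3,5-dimethyl-4H-pyran-4-one F2. Lipase-catalysed kinetic resolution (Amano PS or CAL-B, vinyl acetate, MTBE) acylates the (3R)-carbinol enantiomer to (2R,3R)-2-(6-ethyl-3,5-dimethyl-4-oxo-4H-pyran-2-yl)pentan-3-yl acetate F4, which is removed. It leaves 2-ethyl-6-[(2S,3S)-3-hydroxypentan-2-yl]-3,5-dimethyl-4H-pyran-4-one F3, which TBSCl/imidazole/DMF converts into 7.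

**Step 5 (the same new catalysis in an addition–transposition mode).** The only stereochemical output is the face of the nucleophilic carbon, which depends on both carbinol-face and anti selectivity. Adduct 11 is a vinylogous acetal that the silylium catalyst may ionise, leading to over-addition. The fallback uses known chemistry, sets out from 7 (through its lithium dienolate 8) and comes back at 12. Dienolate 8 is added to 10 (THF, −78 °C), a known 1,2-addition of lateral pyranone anions to aldehydes, giving lithium (4E)-5-ethoxy-4-methyl-2-(PyB)pent-4-en-3-olate F5 as a diastereomer mixture. 1 M HCl/THF brings about the known hydrolytic 1,3-transposition to the E-enal, obtained as a roughly 1:1 mixture of 12 and its epimer (2E,4S)-2-methyl-4-(PyB)pent-2-enal F6. The epimers are separated by preparative HPLC, or, if inseparable, carried through step 6 and separated as the aldols. The material of correct configuration continues as 12.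

**Step 9.** The simple diastereoselection of the open-transition-state lithium dienolate addition (C2/C3 anti) rests on analogy only. The aldolate may undergo retro-aldol reaction, and the acetate may be lost by E1cB elimination before quench. The fallback sets out from 18 and the silyl dienol ether 5 (already made in step 2) and comes back at 21. A BF3·OEt2-mediated Mukaiyama aldol (3 equiv, CH2Cl2, −78 °C; open transition state, Felkin-selective with a bulky enolsilane) gives after aqueous work-up the free alcohol (2R,3R,4R,5S,6E,8R)-5-[(tert-butyldimethylsilyl)oxy]-4,6-dimethyl-2-(PyA)-8-(PyB)non-6-en-3-ol F7. Its diastereomers can be separated at this stage before a separate acetylation (Ac2O, DMAP, pyridine) to 21.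

## Further compounds

F1 | step 3 | lithium 2-(6-ethyl-3,5-dimethyl-4-oxo-4H-pyran-2-yl)pentan-3-olate (racemic syn/anti mixture) | CCc1oc(C(C)C([O-])CC)c(C)c(=O)c1C.[Li+]
F2 | step 3 | rac-anti-2-ethyl-6-(3-hydroxypentan-2-yl)-3,5-dimethyl-4H-pyran-4-one (1:1 mixture of 2S,3S and 2R,3R) | CCc1oc([C@@H](C)[C@@H](O)CC)c(C)c(=O)c1C.CCc1oc([C@H](C)[C@H](O)CC)c(C)c(=O)c1C
F3 | step 3 | 2-ethyl-6-[(2S,3S)-3-hydroxypentan-2-yl]-3,5-dimethyl-4H-pyran-4-one | CCc1oc([C@@H](C)[C@@H](O)CC)c(C)c(=O)c1C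
F4 | step 3 | (2R,3R)-2-(6-ethyl-3,5-dimethyl-4-oxo-4H-pyran-2-yl)pentan-3-yl acetate | CCc1oc([C@H](C)[C@H](OC(C)=O)CC)c(C)c(=O)c1C
F5 | step 5 | lithium (4E)-5-ethoxy-4-methyl-2-(PyB)pent-4-en-3-olate (diastereomer mixture at C2 and C3) | CCO/C=C(\C)C([O-])C(C)c1oc([C@@H](C)[C@@H](O[Si](C)(C)C(C)(C)C)CC)c(C)c(=O)c1C.[Li+]
F6 | step 5 | (2E,4S)-2-methyl-4-(PyB)pent-2-enal (C4 epimer of 12) | O=C/C(C)=C/[C@H](C)c1oc([C@@H](C)[C@@H](O[Si](C)(C)C(C)(C)C)CC)c(C)c(=O)c1C
F7 | step 9 | (2R,3R,4R,5S,6E,8R)-5-[(tert-butyldimethylsilyl)oxy]-4,6-dimethyl-2-(PyA)-8-(PyB)non-6-en-3-ol | CCc1oc([C@H](C)[C@H](O)[C@@H](C)[C@H](O[Si](C)(C)C(C)(C)C)/C(C)=C/[C@@H](C)c2oc([C@@H](C)[C@@H](O[Si](C)(C)C(C)(C)C)CC)c(C)c(=O)c2C)c(C)c(=O)c1C
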